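**Retrosynthetic overview** (lactone numbering: O1, C2 carbonyl, C3 alkylidene carbon, C4 carbinol, C5)
- The oxolanone ring is closed in the last step from an acyclic alkenyl iodide/oxirane and CO2, which forms the C2–C3 bond and the O1–C5 bond in one flask.
- Enabling feature: O1–C5 is an allylic C–O bond (C5 carries the 2-methylprop-1-enyl group) and the neighbouring C4 carries the free OH. C4, C5 and the C4 oxygen therefore map onto a trans-oxirane, which a carboxylate born at C3 opens at its allylic carbon (5-endo, strain release), unveiling the C4–OH.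
- The iodo-oxirane comes from a 4-iodo-2,4-dienol by Sharpless epoxidation (oxirane ring formed here), oxidation and Wittig olefination, followed by exchange of silyl ethers for the two esters.
- The iodo-dienol comes from an enynoate by syn-hydrostannation/iodination and reduction; the enynoate comes from Sonogashira coupling of a homopropargylic silyl ether with ethyl (E)-3-iodoacrylate.
- The alkyne comes from nerol by silylation, SeO2 oxidation and catalytic asymmetric propargylation. Ring order: oxirane (step 9), then the oxolanone (step 15) at the expense of the oxirane.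

Key step: step 15

Assumption: ethyl (2E)-3-iodoprop-2-enoate and (2E)-3-methylpent-2-enoic acid are bought as the geometrically pure E isomers.

Step 1
Reactants: 1 nerol
Product: 2 neryl tert-butyldimethylsilyl ether
Conditions: TBSCl, imidazole, DMF, 0 °C → rt
Reagents that add atoms: tert-butyldimethylsilyl chloride, C[Si](C)(Cl)C(C)(C)C
Why: Imidazole-promoted silylation of the only hydroxyl gives an allylic ether that does not ionise with zerovalent palladium and tolerates the hydride, peroxide and ylide reagents used later.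

Step 2
Reactants: 2 neryl tert-butyldimethylsilyl ether
Product: 3 (2E,6Z)-8-silyloxy-2,6-dimethylocta-2,6-dien-1-ol
Conditions: SeO2 (cat.), t-BuOOH, salicylic acid (cat.), CH2Cl2, 0 °C → rt
Reagents that add atoms: tert-butyl hydroperoxide, CC(C)(C)OO (oxygen transferred through catalytic SeO2, O=[Se]=O)
Why: SeO2 allylic oxidation (ene reaction then [2,3]-sigmatropic shift, Riley oxidation) should take the (E)-methyl group of the electron-richer terminal alkene, the other alkene being deactivated by its allylic oxygen, and gives the (E)-allylic alcohol; any enal 4 formed alongside is carried into step 3.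

Step 3
Reactants: 3 (2E,6Z)-8-silyloxy-2,6-dimethylocta-2,6-dien-1-ol
Product: 4 (2E,6Z)-8-silyloxy-2,6-dimethylocta-2,6-dienal
Conditions: MnO2, CH2Cl2, rt
Reagents that add atoms: none
Why: MnO2 oxidation of a primary allylic alcohol to the enal leaves the silyl ether and both alkene geometries untouched.

Step 4
Reactants: 4 (2E,6Z)-8-silyloxy-2,6-dimethylocta-2,6-dienal; 5 allenylboronic acid pinacol ester
Product: 6 (4S)-homopropargylic alcohol
Conditions: (S)-TRIP [(S)-3,3'-bis(2,4,6-triisopropylphenyl)-1,1'-binaphthyl-2,2'-diyl hydrogen phosphate] (10 mol %), 4 Å MS, toluene, −30 °C; aqueous work-up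
Reagents that add atoms: none
Why: Chiral phosphoric acid-catalysed propargylation of the aldehyde by the allenylboronate through a closed six-membered SE2' transition state; the catalyst controls the new carbinol centre, and the (S)-catalyst is specified on the expectation of Si-face delivery (mirror image of the Re-face preference of the (R)-catalyst with aryl and alkenyl aldehydes), to be confirmed on 6 by Mosher ester analysis.

Step 5
Reactants: 6 (4S)-homopropargylic alcohol
Product: 7 (4S)-bis-silyl ether alkyne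
Conditions: TBSCl, imidazole, DMAP (cat.), DMF, rt
Reagents that add atoms: tert-butyldimethylsilyl chloride, C[Si](C)(Cl)C(C)(C)C
Why: Silylation of the secondary allylic alcohol masks it for the palladium hydride, aluminium hydride and ylide steps without touching the stereocentre.

Step 6
Reactants: 7 (4S)-bis-silyl ether alkyne; 8 ethyl (2E)-3-iodoprop-2-enoate
Product: 9 ethyl (2E)-en-4-ynoate
Conditions: Pd(PPh3)2Cl2 (cat.), CuI (cat.), Et3N, THF, rt
Reagents that add atoms: none
Why: Sonogashira coupling (zerovalent palladium with CuI) of the terminal alkyne with the alkenyl iodide proceeds with retention of the (E)-geometry.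

Step 7
Reactants: 9 ethyl (2E)-en-4-ynoate
Product: 11 ethyl (2E,4E)-4-iodo-2,4-dienoate, via alkenylstannane 10 (not isolated)
Conditions: Pd(PPh3)2Cl2 (cat.), Bu3SnH, THF, 0 °C; then I2, CH2Cl2, 0 °C
Reagents that add atoms: tributyltin hydride, CCCC[SnH](CCCC)CCCC (tin of 10); iodine, II
Why: Palladium-catalysed syn-hydrostannation should deliver hydride to the electron-poor C5 terminus of the enynoate and tin to C4 next to the alkene, and iododestannylation with retention then gives the iodide with H and I cis, the geometry that becomes the (E)-alkylidene of the lactone.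

Step 8
Reactants: 11 ethyl (2E,4E)-4-iodo-2,4-dienoate
Product: 12 (2E,4E)-4-iodo-2,4-dien-1-ol
Conditions: i-Bu2AlH, CH2Cl2, −78 °C
Reagents that add atoms: none
Why: 1,2-Reduction of the conjugated ester by i-Bu2AlH at low temperature gives the primary allylic alcohol and is tolerated by the alkenyl iodide and the silyl ethers.

Step 9
Reactants: 12 (2E,4E)-4-iodo-2,4-dien-1-ol
Product: 13 (2S,3R)-epoxy alcohol
Conditions: Ti(OiPr)4, L-(+)-diethyl tartrate, t-BuOOH, 4 Å MS, CH2Cl2, −20 °C
Reagents that add atoms: tert-butyl hydroperoxide, CC(C)(C)OO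
Why: Sharpless asymmetric epoxidation is confined to the alkene of the allylic alcohol; L-(+)-tartrate should deliver oxygen to the face that gives the (2S)-epoxy alcohol, as with other (E)-2-alken-1-ols, the (E)-alkene fixes the trans relationship, and C3 is R only because the iodoalkenyl group outranks C2.

Step 10
Reactants: 13 (2S,3R)-epoxy alcohol
Product: 14 (2R,3R)-epoxy aldehyde
Conditions: Dess–Martin periodinane, pyridine, CH2Cl2, 0 °C → rt
Reagents that add atoms: none
Why: Buffered Dess–Martin oxidation gives the trans-epoxy aldehyde without epimerisation or oxirane opening (the change of descriptor at C2 is a priority effect only).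

Step 11
Reactants: 14 (2R,3R)-epoxy aldehyde; 15 isopropyltriphenylphosphonium iodide
Product: 16 (2R,3S)-2-(1-iodoalkenyl)-3-(2-methylprop-1-enyl)oxirane bis-silyl ether
Conditions: 15, KN(SiMe3)2, THF, 0 °C; then 14, −78 → 0 °C
Reagents that add atoms: none
Why: Wittig olefination with the non-stabilised isopropylidene ylide turns the aldehyde into the 2-methylprop-1-enyl group (no alkene geometry at stake) and is far faster than any reaction of the ylide with the oxirane or the alkenyl iodide.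

Step 12
Reactants: 16 (2R,3S)-2-(1-iodoalkenyl)-3-(2-methylprop-1-enyl)oxirane bis-silyl ether
Product: 17 iodo-oxirane diol
Conditions: Bu4NF, THF, 0 °C → rt
Reagents that add atoms: none
Why: Fluoride-mediated desilylation frees both alcohols under non-acidic conditions that the acid-sensitive vinyl oxirane tolerates.

Step 13
Reactants: 17 iodo-oxirane diol; 18 (2E)-3-methylpent-2-enoic acid
Product: 19 primary (2E)-3-methylpent-2-enoate with free secondary alcohol
Conditions: DCC, DMAP (cat.), CH2Cl2, −20 °C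
Reagents that add atoms: none
Why: Steglich esterification at low temperature should acylate the unhindered primary allylic alcohol in preference to the secondary one, without isomerising the β,β-disubstituted enoate.

Step 14
Reactants: 19 primary (2E)-3-methylpent-2-enoate with free secondary alcohol
Product: 20 acetate (iodo-oxirane diester)
Conditions: Ac2O, pyridine, DMAP (cat.), CH2Cl2, 0 °C
Reagents that add atoms: acetic anhydride, CC(=O)OC(C)=O
Why: DMAP-catalysed acetylation of the remaining secondary alcohol under basic conditions leaves the oxirane and the alkenyl iodide intact.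

Step 15
Reactants: 20 acetate (iodo-oxirane diester); 21 carbon dioxide
Product: 25 target lactone, via alkenyllithium 22 (not isolated), via lithium carboxylate 23 (not isolated), via epoxy acid 24 (not isolated)
Conditions: t-BuLi (2.0 equiv), THF/Et2O/pentane, −105 °C; CO2 (g), −105 → −78 °C; AcOH, −78 °C → rt
Reagents that add atoms: tert-butyllithium, [Li]C(C)(C)C (lithium of 22 and 23)
Why: Iodine–lithium exchange at −105 °C, which outruns addition of the alkyllithium to the two ester groups (intramolecular attack of the C–Li bond on the acetate is excluded because the ring would hold a trans double bond), gives the configurationally stable alkenyllithium 22, which CO2 carboxylates with retention to form the C2–C3 bond (23). On protonation, the carboxyl oxygen of acid 24 attacks the oxirane carbon that carries the 2-methylprop-1-enyl group, which forms the O1–C5 bond and frees the C4 hydroxyl; the closest known reaction types are the carboxylation of alkenyllithiums and the spontaneous or acid-induced lactonisation of β,γ-epoxy acids to trans-β-hydroxy-γ-lactones. The oxolanone ring closes in the 5-endo mode of oxirane opening, driven by release of oxirane strain, whereas the 4-exo alternative would give a strained β-lactone at a carbon deactivated by the adjoining acrylate. C5 is set by backside attack, that is inversion of the (S)-oxirane carbon to (5R); C4 keeps its oxygen and becomes (4S); and the exocyclic (E)-geometry is inherited from the alkenyl iodide, whose iodine is cis to the vinylic hydrogen. The step needs regioselective opening at C5, which the allylic, cation-stabilising 2-methylprop-1-enyl group secures, and survival of the alkenyllithium next to the oxirane and the esters, for which the very low temperature, exact stoichiometry and immediate CO2 quench are relied on.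

**Compound list**
1 | nerol, (2Z)-3,7-dimethylocta-2,6-dien-1-ol | CC(C)=CCC/C(C)=C\CO | starting material
2 | tert-butyl{[(2Z)-3,7-dimethylocta-2,6-dien-1-yl]oxy}dimethylsilane | CC(C)=CCC/C(C)=C\CO[Si](C)(C)C(C)(C)C | intermediate
3 | (2E,6Z)-8-[(tert-butyldimethylsilyl)oxy]-2,6-dimethylocta-2,6-dien-1-ol | OC/C(C)=C/CC/C(C)=C\CO[Si](C)(C)C(C)(C)C | intermediate
4 | (2E,6Z)-8-[(tert-butyldimethylsilyl)oxy]-2,6-dimethylocta-2,6-dienal | O=C/C(C)=C/CC/C(C)=C\CO[Si](C)(C)C(C)(C)C | intermediate
5 | allenylboronic acid pinacol ester, 4,4,5,5-tetramethyl-2-(propa-1,2-dien-1-yl)-1,3,2-dioxaborolane | C=C=CB1OC(C)(C)C(C)(C)O1 | starting material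
6 | (4S,5E,9Z)-11-[(tert-butyldimethylsilyl)oxy]-5,9-dimethylundeca-5,9-dien-1-yn-4-ol | C#CC[C@H](O)/C(C)=C/CC/C(C)=C\CO[Si](C)(C)C(C)(C)C | intermediate
7 | (4S,5E,9Z)-4,11-bis[(tert-butyldimethylsilyl)oxy]-5,9-dimethylundeca-5,9-dien-1-yne | C#CC[C@H](O[Si](C)(C)C(C)(C)C)/C(C)=C/CC/C(C)=C\CO[Si](C)(C)C(C)(C)C | intermediate
8 | ethyl (2E)-3-iodoprop-2-enoate | CCOC(=O)/C=C/I | starting material
9 | ethyl (2E,7S,8E,12Z)-7,14-bis[(tert-butyldimethylsilyl)oxy]-8,12-dimethyltetradeca-2,8,12-trien-4-ynoate | CCOC(=O)/C=C/C#CC[C@H](O[Si](C)(C)C(C)(C)C)/C(C)=C/CC/C(C)=C\CO[Si](C)(C)C(C)(C)C | intermediate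
10 | ethyl (2E,4E,7S,8E,12Z)-7,14-bis[(tert-butyldimethylsilyl)oxy]-8,12-dimethyl-4-(tributylstannyl)tetradeca-2,4,8,12-tetraenoate | CCOC(=O)/C=C/C(/[Sn](CCCC)(CCCC)CCCC)=C\C[C@H](O[Si](C)(C)C(C)(C)C)/C(C)=C/CC/C(C)=C\CO[Si](C)(C)C(C)(C)C | intermediate
11 | ethyl (2E,4E,7S,8E,12Z)-7,14-bis[(tert-butyldimethylsilyl)oxy]-4-iodo-8,12-dimethyltetradeca-2,4,8,12-tetraenoate | CCOC(=O)/C=C/C(/I)=C\C[C@H](O[Si](C)(C)C(C)(C)C)/C(C)=C/CC/C(C)=C\CO[Si](C)(C)C(C)(C)C | intermediate
12 | (2E,4E,7S,8E,12Z)-7,14-bis[(tert-butyldimethylsilyl)oxy]-4-iodo-8,12-dimethyltetradeca-2,4,8,12-tetraen-1-ol | OC/C=C/C(/I)=C\C[C@H](O[Si](C)(C)C(C)(C)C)/C(C)=C/CC/C(C)=C\CO[Si](C)(C)C(C)(C)C | intermediate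
13 | {(2S,3R)-3-[(1E,4S,5E,9Z)-4,11-bis[(tert-butyldimethylsilyl)oxy]-1-iodo-5,9-dimethylundeca-1,5,9-trien-1-yl]oxiran-2-yl}methanol | OC[C@@H]1O[C@H]1C(/I)=C\C[C@H](O[Si](C)(C)C(C)(C)C)/C(C)=C/CC/C(C)=C\CO[Si](C)(C)C(C)(C)C | intermediate
14 | (2R,3R)-3-[(1E,4S,5E,9Z)-4,11-bis[(tert-butyldimethylsilyl)oxy]-1-iodo-5,9-dimethylundeca-1,5,9-trien-1-yl]oxirane-2-carbaldehyde | O=C[C@@H]1O[C@H]1C(/I)=C\C[C@H](O[Si](C)(C)C(C)(C)C)/C(C)=C/CC/C(C)=C\CO[Si](C)(C)C(C)(C)C | intermediate
15 | isopropyltriphenylphosphonium iodide | CC(C)[P+](c1ccccc1)(c1ccccc1)c1ccccc1.[I-] | starting material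
16 | (2R,3S)-2-[(1E,4S,5E,9Z)-4,11-bis[(tert-butyldimethylsilyl)oxy]-1-iodo-5,9-dimethylundeca-1,5,9-trien-1-yl]-3-(2-methylprop-1-en-1-yl)oxirane | CC(C)=C[C@@H]1O[C@H]1C(/I)=C\C[C@H](O[Si](C)(C)C(C)(C)C)/C(C)=C/CC/C(C)=C\CO[Si](C)(C)C(C)(C)C | intermediate
17 | (2Z,6E,8S,10E)-11-iodo-3,7-dimethyl-11-[(2R,3S)-3-(2-methylprop-1-en-1-yl)oxiran-2-yl]undeca-2,6,10-triene-1,8-diol | CC(C)=C[C@@H]1O[C@H]1C(/I)=C\C[C@H](O)/C(C)=C/CC/C(C)=C\CO | intermediate
18 | (2E)-3-methylpent-2-enoic acid | CC/C(C)=C/C(=O)O | starting material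
19 | (2Z,6E,8S,10E)-8-hydroxy-11-iodo-3,7-dimethyl-11-[(2R,3S)-3-(2-methylprop-1-en-1-yl)oxiran-2-yl]undeca-2,6,10-trien-1-yl (2E)-3-methylpent-2-enoate | CC/C(C)=C/C(=O)OC/C=C(/C)CC/C=C(\C)[C@H](C/C=C(/I)[C@@H]1O[C@H]1C=C(C)C)O | intermediate
20 | (2Z,6E,8S,10E)-8-(acetyloxy)-11-iodo-3,7-dimethyl-11-[(2R,3S)-3-(2-methylprop-1-en-1-yl)oxiran-2-yl]undeca-2,6,10-trien-1-yl (2E)-3-methylpent-2-enoate | CC/C(C)=C/C(=O)OC/C=C(/C)CC/C=C(\C)[C@H](C/C=C(/I)[C@@H]1O[C@H]1C=C(C)C)OC(C)=O | intermediate
21 | carbon dioxide | O=C=O | starting material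
22 | alkenyllithium from 20 (C–Li in place of C–I, geometry retained) | CC/C(C)=C/C(=O)OC/C=C(/C)CC/C=C(\C)[C@H](C/C=C(/[Li])[C@@H]1O[C@H]1C=C(C)C)OC(C)=O | intermediate
23 | lithium (2E,5S,6E,10Z)-5-(acetyloxy)-6,10-dimethyl-12-{[(2E)-3-methylpent-2-enoyl]oxy}-2-[(2S,3S)-3-(2-methylprop-1-en-1-yl)oxiran-2-yl]dodeca-2,6,10-trienoate | CC/C(C)=C/C(=O)OC/C=C(/C)CC/C=C(\C)[C@H](C/C=C(/C(=O)[O-])[C@@H]1O[C@H]1C=C(C)C)OC(C)=O.[Li+] | intermediate
24 | (2E,5S,6E,10Z)-5-(acetyloxy)-6,10-dimethyl-12-{[(2E)-3-methylpent-2-enoyl]oxy}-2-[(2S,3S)-3-(2-methylprop-1-en-1-yl)oxiran-2-yl]dodeca-2,6,10-trienoic acid | CC/C(C)=C/C(=O)OC/C=C(/C)CC/C=C(\C)[C@H](C/C=C(/C(=O)O)[C@@H]1O[C@H]1C=C(C)C)OC(C)=O | intermediate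
25 | (2Z,6E,8S,10E)-8-(acetyloxy)-10-[(4S,5R)-4-hydroxy-5-(2-methylprop-1-en-1-yl)-2-oxooxolan-3-ylidene]-3,7-dimethyldeca-2,6-dien-1-yl (2E)-3-methylpent-2-enoate | CC/C(C)=C/C(=O)OC/C=C(/C)CC/C=C(\C)[C@H](C/C=C1/C(=O)O[C@H](C=C(C)C)[C@H]1O)OC(C)=O | target

Total step count: 15. Longest linear sequence: 15 steps (1 → 25).

**Steps most likely to fail**

1. Step 15. What may go wrong: attack of tert-butyllithium or of the alkenyllithium on the acetate and enoate carbonyl groups, or β-elimination of the oxirane from the alkenyllithium to an allenyl alkoxide before CO2 is admitted. Fallback (ester-free key step, then the esters): setting out from 16, the same exchange, carboxylation and acidification (t-BuLi, −105 °C; CO2; AcOH) would pass through the alkenyllithium F1, the lithium carboxylate F2 and the epoxy acid F3 to the bis-silyl hydroxy lactone F4. TIPSOTf/2,6-lutidine would then give the C4 triisopropylsilyl ether F5, and HF·pyridine/pyridine in THF at 0 °C would remove both tert-butyldimethylsilyl groups to give the diol F6. DCC/DMAP with 18 would give the primary ester F7, and Ac2O/pyridine would give the acetate F8. HF·pyridine in MeCN would remove the triisopropylsilyl group and the sequence comes back to the route at 25.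

2. Step 7. What may go wrong: delivery of tin to C5 instead of C4 across the conjugated enyne, or competing conjugate reduction of the enoate. Fallback (iodide installed on a 2-ynoate, where tin goes α to the ester, then two-carbon extension): setting out from 7, n-BuLi and methyl chloroformate would give the ynoate F9. Pd(PPh3)4/Bu3SnH would give the α-stannyl enoate F10, I2 the α-iodo enoate F11, i-Bu2AlH the iodo allylic alcohol F12 and MnO2 the iodo enal F13. Horner–Wadsworth–Emmons olefination with triethyl phosphonoacetate (LiCl, DBU, MeCN) comes back to the route at 11.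

3. Step 4. What may go wrong: insufficient or reversed enantiofacial discrimination in the propargylation of the α-branched enal. Fallback (racemic addition, then enzymatic kinetic resolution): setting out from 4, a Barbier propargylation (Zn, propargyl bromide, THF/aq. NH4Cl) would give the racemic alcohol F14. A lipase (Burkholderia cepacia lipase, vinyl acetate, MTBE) is expected by the empirical size rule to acetylate the (R)-enantiomer to the (R)-acetate F15, leaving the (S)-alcohol, which comes back to the route at 6.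

Further compounds
F1 | step 15 | alkenyllithium from 16 (C–Li in place of C–I) | CC(C)=C[C@@H]1O[C@H]1C(/[Li])=C\C[C@H](O[Si](C)(C)C(C)(C)C)/C(C)=C/CC/C(C)=C\CO[Si](C)(C)C(C)(C)C
F2 | step 15 | lithium carboxylate from F1 and CO2 | CC(C)=C[C@@H]1O[C@H]1C(/C(=O)[O-])=C\C[C@H](O[Si](C)(C)C(C)(C)C)/C(C)=C/CC/C(C)=C\CO[Si](C)(C)C(C)(C)C.[Li+]
F3 | step 15 | (2E,5S,6E,10Z)-5,12-bis[(tert-butyldimethylsilyl)oxy]-6,10-dimethyl-2-[(2S,3S)-3-(2-methylprop-1-en-1-yl)oxiran-2-yl]dodeca-2,6,10-trienoic acid | CC(C)=C[C@@H]1O[C@H]1C(/C(=O)O)=C\C[C@H](O[Si](C)(C)C(C)(C)C)/C(C)=C/CC/C(C)=C\CO[Si](C)(C)C(C)(C)C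
F4 | step 15 | (3E,4S,5R)-3-[(3S,4E,8Z)-3,10-bis[(tert-butyldimethylsilyl)oxy]-4,8-dimethyldeca-4,8-dien-1-ylidene]-4-hydroxy-5-(2-methylprop-1-en-1-yl)oxolan-2-one | CC(C)(C)[Si](C)(C)OC/C=C(/C)CC/C=C(\C)[C@H](C/C=C1/C(=O)O[C@H](C=C(C)C)[C@H]1O)O[Si](C)(C)C(C)(C)C
F5 | step 15 | C4 triisopropylsilyl ether of F4 | CC(C)(C)[Si](C)(C)OC/C=C(/C)CC/C=C(\C)[C@H](C/C=C1/C(=O)O[C@H](C=C(C)C)[C@H]1O[Si](C(C)C)(C(C)C)C(C)C)O[Si](C)(C)C(C)(C)C
F6 | step 15 | side-chain diol with C4 triisopropylsilyl ether | OC/C=C(/C)CC/C=C(\C)[C@H](C/C=C1/C(=O)O[C@H](C=C(C)C)[C@H]1O[Si](C(C)C)(C(C)C)C(C)C)O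
F7 | step 15 | primary (2E)-3-methylpent-2-enoate of F6 | CC/C(C)=C/C(=O)OC/C=C(/C)CC/C=C(\C)[C@H](C/C=C1/C(=O)O[C@H](C=C(C)C)[C@H]1O[Si](C(C)C)(C(C)C)C(C)C)O
F8 | step 15 | C4 triisopropylsilyl ether of 25 | CC/C(C)=C/C(=O)OC/C=C(/C)CC/C=C(\C)[C@H](C/C=C1/C(=O)O[C@H](C=C(C)C)[C@H]1O[Si](C(C)C)(C(C)C)C(C)C)OC(C)=O
F9 | step 7 | methyl (5S,6E,10Z)-5,12-bis[(tert-butyldimethylsilyl)oxy]-6,10-dimethyldodeca-6,10-dien-2-ynoate | COC(=O)C#CC[C@H](O[Si](C)(C)C(C)(C)C)/C(C)=C/CC/C(C)=C\CO[Si](C)(C)C(C)(C)C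
F10 | step 7 | methyl (2E,5S,6E,10Z)-5,12-bis[(tert-butyldimethylsilyl)oxy]-6,10-dimethyl-2-(tributylstannyl)dodeca-2,6,10-trienoate | COC(=O)/C([Sn](CCCC)(CCCC)CCCC)=C\C[C@H](O[Si](C)(C)C(C)(C)C)/C(C)=C/CC/C(C)=C\CO[Si](C)(C)C(C)(C)C
F11 | step 7 | methyl (2E,5S,6E,10Z)-5,12-bis[(tert-butyldimethylsilyl)oxy]-2-iodo-6,10-dimethyldodeca-2,6,10-trienoate | COC(=O)/C(I)=C\C[C@H](O[Si](C)(C)C(C)(C)C)/C(C)=C/CC/C(C)=C\CO[Si](C)(C)C(C)(C)C
F12 | step 7 | (2E,5S,6E,10Z)-5,12-bis[(tert-butyldimethylsilyl)oxy]-2-iodo-6,10-dimethyldodeca-2,6,10-trien-1-ol | OC/C(I)=C\C[C@H](O[Si](C)(C)C(C)(C)C)/C(C)=C/CC/C(C)=C\CO[Si](C)(C)C(C)(C)C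
F13 | step 7 | (2E,5S,6E,10Z)-5,12-bis[(tert-butyldimethylsilyl)oxy]-2-iodo-6,10-dimethyldodeca-2,6,10-trienal | O=C/C(I)=C\C[C@H](O[Si](C)(C)C(C)(C)C)/C(C)=C/CC/C(C)=C\CO[Si](C)(C)C(C)(C)C
F14 | step 4 | racemic (5E,9Z)-11-[(tert-butyldimethylsilyl)oxy]-5,9-dimethylundeca-5,9-dien-1-yn-4-ol | C#CCC(O)/C(C)=C/CC/C(C)=C\CO[Si](C)(C)C(C)(C)C
F15 | step 4 | (4R,5E,9Z)-11-[(tert-butyldimethylsilyl)oxy]-5,9-dimethylundeca-5,9-dien-1-yn-4-yl acetate | C#CC[C@@H](OC(C)=O)/C(C)=C/CC/C(C)=C\CO[Si](C)(C)C(C)(C)C
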